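4 questions stand on gamma, alpha and epsilon: which flask holds most target, and how much target each holds. I answered them from one crossing read out of the earlier runs.

| setting | autumn | dawn | noon | gamma | alpha | epsilon |
|---|---|---|---|---|---|---|
| substrate | 5 mM | 20 mM | 10 mM | 10 mM | 10 mM | 10 mM |
| other conformer | 10 mM | 10 mM | 20 mM | 10.0 mM | 10.0 mM | 10.0 mM |
| temperature | 58 °C | 74 °C | 58 °C | 50 °C | 80 °C | 65 °C |
| remark | run made earlier | run made earlier | run made earlier |  |  |  |
| time |  |  |  | 3.0 h | 3.0 h | 3.0 h |

- autumn (time / h: target / %, substrate / %): 0.250: 2.9, 26.2; 0.500: 4.8, 21.7; 1.00: 8.4, 14.9; 2.00: 11.9, 8.2; 4.00: 15.2, 2.7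
- dawn (time / min: target / %, substrate / %): 6.00: 9.1, 37.3; 15.0: 15.2, 20.6; 30.0: 19.5, 10.2; 50.0: 20.8, 4.0; 80.0: 21.1, 1.5
- noon (time / h: target / %, substrate / %): 0.667: 5.5, 14.7; 1.33: 8.2, 9.8; 2.00: 10.1, 6.1; 3.00: 11.9, 4.2; 4.00: 11.4, 1.6

(readings scatter by 0.5 percentage points)

- the flask with the highest amount of target, in percent of the substrate and other conformer together charged ("all alike" if they lie within 1.5 percentage points) (gamma / alpha / epsilon / all alike)
- final target, as a percentage of the substrate and other conformer together charged, in gamma
- final target, as a percentage of the substrate and other conformer together charged, in alpha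
- final target, as a percentage of the substrate and other conformer together charged, in epsilon

- in a conversion other conformer counts as not yet reacted

I turned the amount first. Substrate seemed to leave by a first-order road to target and a second-order loss, since at 58 °C the last target reading was 15.2% in autumn and 11.4% in noon, which charged more of both substrate and other conformer. I therefore took the share of used substrate reaching target as c\*/(c\*+c), with c the substrate level. Over its first interval autumn gave a share of 40.7% at a mean level of 4.46 mM, so c\* was 3.06 mM. Noon gave 29.5% at 7.20 mM, so c\* was 3.02 mM. The two readings came from different runs and agreed, so I kept autumn's, 3.06 mM at 58 °C, as my crossing level c\*, the substrate concentration at which both roads run equally fast.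

Temperature came next. Dawn's first interval, with a share of 31.0% at 15.6 mM, read c\* as 7.00 mM at 74 °C, higher than at 58 °C. That is an activation-energy gap of 49.5 kJ mol⁻¹, which puts c\* at 1.96 mM in gamma, 4.44 mM in epsilon and 9.37 mM in alpha.

Summed down from a charge C to nothing, the overall selectivity is F = (c\*/C)·ln(1+C/c\*). Substrate is half of the charge, so by this sum the first-order road is given 17.7% in gamma, 26.2% in epsilon and 34.0% in alpha. The same sum for dawn gives 31.5% against a last target reading of 21.1%, so I held these as a ranking, not as target amounts.

Time mattered for gamma, which is colder than autumn, and autumn still held 2.7% substrate at 4.00 h. Other conformer no run read, and the flasks charge equal amounts.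

The forecast chose alpha, with 12% in gamma, 21% in alpha and 19.5% in epsilon, and said “I treat that conformer as essentially unproductive”. My alpha road share stands above its number.

    other conformer → isomer of the product (k = 0.00590 min⁻¹, Ea = 107 kJ mol⁻¹)
    target ⇌ isomer of the product (K = 1.30, k = 0.0270 min⁻¹, Ea = 120 kJ mol⁻¹, ΔH = 12.0 kJ mol⁻¹)
    substrate ⇌ other conformer (K = 3.00, k = 0.00450 min⁻¹, Ea = 105 kJ mol⁻¹, ΔH = −90.0 kJ mol⁻¹)
    2 substrate → self-condensation product (k = 2.80 M⁻¹ min⁻¹, Ea = 48.0 kJ mol⁻¹)
    substrate → target (k = 0.0580 min⁻¹, Ea = 97.0 kJ mol⁻¹)
    (constants at 80 °C)

Alpha held most, 30.1% against 18.9% in epsilon and 10.4% in gamma, and with the step from other conformer to isomer of the product struck out alpha gave 19.4%. The crossing level left the second-order road 16.0% in alpha, and with substrate down to 0.383% the flask held 14.9% self-condensation product.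

In the neighbour flask, gamma repeated at 75 °C, c\* comes to 7.36 mM, which leaves 18.4% for the second-order road. The computed flask holds 17.0% self-condensation product and 24.6% target.

The numbers in the tables were computed with made-up constants, noise included.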